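Atoms are numbered as in germacranolides: ring A is the ten-membered carbocycle C1–C10 (C1=C10, C4=C5), ring B the lactone O–C6–C7–C11(=C13)–C12. The plan cuts C3–C4, the bond that joins the homoallylic CH2 (C3) to the alkenyl carbon C4 in the 1,5-diene C10=C1–C2–C3–C4=C5. The key step closes ring A there by an intramolecular Negishi coupling: a homoallylic zinc reagent at C3 meets the alkenyl bromide at C4 with retention, so both olefin geometries are built beforehand. Its precursor is the cis-fused ring B carrying a 2-bromoalkenyl arm on C6 and a bromo-terminated alkenyl arm on C7; the cis fusion holds both arms on one face.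

Key step: step 12

Remark: the 8-phenylmenthol enantiomer used in step 7 is chosen to leave the Re face of C7 open in the allylindium reagent.

Step 1
Reactants: 1 3-[(tert-butyldimethylsilyl)oxy]propanal; 2 ethyl 2-[bis(2,2,2-trifluoroethoxy)phosphoryl]propanoate
Product: 3 ethyl (2Z)-5-[(tert-butyldimethylsilyl)oxy]-2-methylpent-2-enoate
Conditions: KN(SiMe3)2, 18-crown-6, THF, −78 °C
Reagents that add atoms: none
Why: Still–Gennari olefination, in which the electron-poor bis(trifluoroethyl) phosphonate collapses fast from the kinetic adduct and should give the (Z)-trisubstituted enoate that stores the C1=C10 geometry (C9 cis to C2).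

Step 2
Reactants: 3 ethyl (2Z)-5-[(tert-butyldimethylsilyl)oxy]-2-methylpent-2-enoate
Product: 4 (2Z)-5-[(tert-butyldimethylsilyl)oxy]-2-methylpent-2-en-1-ol
Conditions: i-Bu2AlH (2.2 equiv), CH2Cl2, −78 °C; aq. potassium sodium tartrate
Reagents that add atoms: none
Why: 1,2-reduction of the enoate by the aluminium hydride should give the allylic alcohol without touching the olefin geometry or the silyl ether.

Step 3
Reactants: 4 (2Z)-5-[(tert-butyldimethylsilyl)oxy]-2-methylpent-2-en-1-ol
Product: 5 (2Z)-5-[(tert-butyldimethylsilyl)oxy]-2-methylpent-2-enal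
Conditions: Dess–Martin periodinane, NaHCO3, CH2Cl2, 0 °C
Reagents that add atoms: none
Why: Dess–Martin oxidation under buffered, non-acidic conditions should give the (Z)-enal without isomerization to the (E)-isomer; it is used at once.

Step 4
Reactants: 5 (2Z)-5-[(tert-butyldimethylsilyl)oxy]-2-methylpent-2-enal
Product: 6 (4S,5Z)-8-[(tert-butyldimethylsilyl)oxy]-5-methylocta-1,5-dien-4-ol
Conditions: (−)-Ipc2B(allyl), Et2O, −78 °C; then NaOH, H2O2, 0 °C to rt
Reagents that add atoms: (−)-B-allyldiisopinocampheylborane, C=CCB([C@@H]1C[C@@H]2C[C@H]([C@H]1C)C2(C)C)[C@@H]1C[C@@H]2C[C@H]([C@H]1C)C2(C)C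
Why: Brown allylation through a chair six-membered transition state, in which the isopinocampheyl groups derived from (+)-α-pinene select the aldehyde face that gives the (4S) carbinol, the future C9.

Step 5
Reactants: 6 (4S,5Z)-8-[(tert-butyldimethylsilyl)oxy]-5-methylocta-1,5-dien-4-ol
Product: 7 (4S,5Z)-8-[(tert-butyldimethylsilyl)oxy]-5-methylocta-1,5-dien-4-yl acetate
Conditions: Ac2O, pyridine, DMAP (cat.), CH2Cl2, rt
Reagents that add atoms: acetic anhydride, CC(=O)OC(C)=O
Why: DMAP-catalysed acetylation installs the C9 acetate of the target early, where it also protects the carbinol, and does not touch the stereocenter.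

Step 6
Reactants: 7 (4S,5Z)-8-[(tert-butyldimethylsilyl)oxy]-5-methylocta-1,5-dien-4-yl acetate
Product: 8 (4S,5Z)-8-bromo-5-methylocta-1,5-dien-4-yl acetate
Conditions: Ph3PBr2, CH2Cl2, 0 °C to rt
Reagents that add atoms: dibromotriphenylphosphorane, BrP(Br)(c1ccccc1)(c1ccccc1)c1ccccc1
Why: Bromodesilylation, in which the primary silyl ether is turned into an oxyphosphonium ion that bromide displaces by SN2, should give the C3 bromide in one operation and leave the secondary acetate alone.

Step 7
Reactants: 9 2-(bromomethyl)prop-2-enoic acid; 10 5-methyl-2-(2-phenylpropan-2-yl)cyclohexan-1-ol (8-phenylmenthol, using the enantiomer that gives 16 in step 10)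
Product: 12 5-methyl-2-(2-phenylpropan-2-yl)cyclohexyl 2-(bromomethyl)prop-2-enoate, via acid chloride 11 (not isolated)
Conditions: (COCl)2, DMF (cat.), CH2Cl2, 0 °C to rt; then 10, 2,6-lutidine, CH2Cl2, 40 °C
Reagents that add atoms: none
Why: Esterification through the acyl chloride should acylate the hindered auxiliary alcohol, while 2,6-lutidine is too hindered to displace the allylic bromide.

Step 8
Reactants: 8 (4S,5Z)-8-bromo-5-methylocta-1,5-dien-4-yl acetate; 12 5-methyl-2-(2-phenylpropan-2-yl)cyclohexyl 2-(bromomethyl)prop-2-enoate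
Product: 13 5-methyl-2-(2-phenylpropan-2-yl)cyclohexyl (2Z,5S,6Z)-5-(acetyloxy)-9-bromo-2-(bromomethyl)-6-methylnona-2,6-dienoate
Conditions: second-generation Hoveyda–Grubbs catalyst (5 mol %), 12 (3 equiv), CH2Cl2, 40 °C
Reagents that add atoms: none
Why: Olefin cross-metathesis of the terminal alkene with a 1,1-disubstituted acrylate that does not homodimerize should give the trisubstituted enoate as its thermodynamic isomer (C8 trans to the ester, cis to CH2Br), the hindered C1=C10 bond staying out of the reaction.

Step 9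
Reactants: 14 4-bromofuran-2(5H)-one
Product: 15 4-bromo-2,5-dihydrofuran-2-ol
Conditions: i-Bu2AlH (1.1 equiv), CH2Cl2, −78 °C; aq. potassium sodium tartrate; used crude
Reagents that add atoms: none
Why: Half-reduction of the butenolide should give the lactol, a masked 3-bromo-4-hydroxybut-2-enal whose five-membered ring fixes C6 and C15 cis across C4=C5 and keeps the C15 oxygen distinct from the aldehyde carbon C6.

Step 10
Reactants: 13 5-methyl-2-(2-phenylpropan-2-yl)cyclohexyl (2Z,5S,6Z)-5-(acetyloxy)-9-bromo-2-(bromomethyl)-6-methylnona-2,6-dienoate; 15 4-bromo-2,5-dihydrofuran-2-ol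
Product: 17 (4R,5S)-4-[(2S,3Z)-2-(acetyloxy)-6-bromo-3-methylhex-3-en-1-yl]-5-[(1E)-2-bromo-3-hydroxyprop-1-en-1-yl]-3-methylideneoxolan-2-one, via syn-hydroxy ester 16 (not isolated)
Conditions: In powder, 15 (2 equiv), THF/H2O (3:1), rt; then TsOH·H2O (cat.), toluene, 40 °C
Reagents that add atoms: none
Why: Indium-mediated Barbier allylation, in which the (Z)-allylindium adds through a chair six-membered transition state to the open hydroxy-enal form of 15 and should give the syn adduct (C6 and C7 set together, later the cis ring fusion), the phenyl group of the auxiliary covering one face of C7 so that the pair forms in the sense shown, after which acid closes the five-membered lactone on the C6 hydroxyl with loss of the auxiliary, any epimeric syn adduct being a separable diastereomer because C9 is already fixed.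

Step 11
Reactants: 17 (4R,5S)-4-[(2S,3Z)-2-(acetyloxy)-6-bromo-3-methylhex-3-en-1-yl]-5-[(1E)-2-bromo-3-hydroxyprop-1-en-1-yl]-3-methylideneoxolan-2-one
Product: 18 (2E)-3-[(2S,3R)-3-[(2S,3Z)-2-(acetyloxy)-6-bromo-3-methylhex-3-en-1-yl]-4-methylidene-5-oxooxolan-2-yl]-2-bromoprop-2-en-1-yl 3-methylbutanoate
Conditions: 3-methylbutanoyl chloride, pyridine, CH2Cl2, 0 °C
Reagents that add atoms: 3-methylbutanoyl chloride, CC(C)CC(Cl)=O
Why: Acylation of the only free hydroxyl (the primary allylic C15–OH) should give the isovalerate without touching any stereocenter.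

Step 12
Reactants: 18 (2E)-3-[(2S,3R)-3-[(2S,3Z)-2-(acetyloxy)-6-bromo-3-methylhex-3-en-1-yl]-4-methylidene-5-oxooxolan-2-yl]-2-bromoprop-2-en-1-yl 3-methylbutanoate
Product: 20 CNP0398030.1, via homoallylic zinc bromide 19 (not isolated)
Conditions: Zn dust, LiCl, THF, 50 °C; then slow addition (syringe pump) to Pd2(dba)3 (5 mol %), SPhos (12 mol %), THF/NMP, 50 °C, 2 mM
Reagents that add atoms: none
Why: Zinc should insert only into the primary C3–Br bond (the alkenyl C4–Br bond and the allylic esters are inert to Zn/LiCl) to give 19; zerovalent palladium then adds oxidatively to the alkenyl bromide with retention, the alkyl group passes from zinc to divalent palladium within the molecule and reductive elimination forms C3–C4. The closest known reaction type is the Negishi coupling of homoallylic zinc reagents with alkenyl halides used to build 1,5-dienes, with B-alkyl Suzuki–Miyaura macrocyclization as the ring-closing analogue. Ring A is closed end to end as a ten-membered ring through an eleven-membered palladacycle, and no small-ring Heck closure onto C13 can compete because palladium on C4 stands trans to C6. No stereocenter is formed, and the (4Z) and (1(10)Z) geometries and the three stereocenters are carried through unchanged. The step needs cyclization to win over oligomerization and over β-hydride loss, which slow addition at high dilution, the cis-fused ring B that holds both arms on one face and the bulky electron-rich SPhos ligand should secure.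

Compound list
1 | 3-[(tert-butyldimethylsilyl)oxy]propanal | O=CCCO[Si](C)(C)C(C)(C)C | starting material
2 | ethyl 2-[bis(2,2,2-trifluoroethoxy)phosphoryl]propanoate | CCOC(=O)C(C)P(=O)(OCC(F)(F)F)OCC(F)(F)F | starting material
3 | ethyl (2Z)-5-[(tert-butyldimethylsilyl)oxy]-2-methylpent-2-enoate | CCOC(=O)/C(C)=C\CCO[Si](C)(C)C(C)(C)C | intermediate
4 | (2Z)-5-[(tert-butyldimethylsilyl)oxy]-2-methylpent-2-en-1-ol | OC/C(C)=C\CCO[Si](C)(C)C(C)(C)C | intermediate
5 | (2Z)-5-[(tert-butyldimethylsilyl)oxy]-2-methylpent-2-enal | O=C/C(C)=C\CCO[Si](C)(C)C(C)(C)C | intermediate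
6 | (4S,5Z)-8-[(tert-butyldimethylsilyl)oxy]-5-methylocta-1,5-dien-4-ol | C=CC[C@H](O)/C(C)=C\CCO[Si](C)(C)C(C)(C)C | intermediate
7 | (4S,5Z)-8-[(tert-butyldimethylsilyl)oxy]-5-methylocta-1,5-dien-4-yl acetate | C=CC[C@H](OC(C)=O)/C(C)=C\CCO[Si](C)(C)C(C)(C)C | intermediate
8 | (4S,5Z)-8-bromo-5-methylocta-1,5-dien-4-yl acetate | C=CC[C@H](OC(C)=O)/C(C)=C\CCBr | intermediate
9 | 2-(bromomethyl)prop-2-enoic acid | C=C(CBr)C(=O)O | starting material
10 | 5-methyl-2-(2-phenylpropan-2-yl)cyclohexan-1-ol, 8-phenylmenthol (one enantiomer; the auxiliary is drawn without its configuration here and in 12, 13, 16 and F3) | CC1CCC(C(C1)O)C(C)(C)c1ccccc1 | starting material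
11 | 2-(bromomethyl)prop-2-enoyl chloride (formed in the flask) | C=C(CBr)C(Cl)=O | intermediate
12 | 5-methyl-2-(2-phenylpropan-2-yl)cyclohexyl 2-(bromomethyl)prop-2-enoate | CC1CCC(C(C1)OC(=O)C(=C)CBr)C(C)(C)c1ccccc1 | intermediate
13 | 5-methyl-2-(2-phenylpropan-2-yl)cyclohexyl (2Z,5S,6Z)-5-(acetyloxy)-9-bromo-2-(bromomethyl)-6-methylnona-2,6-dienoate | CC1CCC(C(C1)OC(=O)/C(CBr)=C/C[C@H](OC(C)=O)/C(C)=C\CCBr)C(C)(C)c1ccccc1 | intermediate
14 | 4-bromofuran-2(5H)-one | O=C1C=C(Br)CO1 | starting material
15 | 4-bromo-2,5-dihydrofuran-2-ol (racemic lactol) | OC1C=C(Br)CO1 | intermediate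
16 | 5-methyl-2-(2-phenylpropan-2-yl)cyclohexyl (3R,4S,5E)-3-[(2S,3Z)-2-(acetyloxy)-6-bromo-3-methylhex-3-en-1-yl]-6-bromo-4,7-dihydroxy-2-methylidenehept-5-enoate (formed in the flask) | CC1CCC(C(C1)OC(=O)C(=C)[C@H]([C@H](O)/C=C(\CO)Br)C[C@H](OC(C)=O)/C(C)=C\CCBr)C(C)(C)c1ccccc1 | intermediate
17 | (4R,5S)-4-[(2S,3Z)-2-(acetyloxy)-6-bromo-3-methylhex-3-en-1-yl]-5-[(1E)-2-bromo-3-hydroxyprop-1-en-1-yl]-3-methylideneoxolan-2-one | C=C1C(=O)O[C@H](/C=C(\CO)Br)[C@@H]1C[C@@H](/C(=C\CCBr)C)OC(C)=O | intermediate
18 | (2E)-3-[(2S,3R)-3-[(2S,3Z)-2-(acetyloxy)-6-bromo-3-methylhex-3-en-1-yl]-4-methylidene-5-oxooxolan-2-yl]-2-bromoprop-2-en-1-yl 3-methylbutanoate | C=C1C(=O)O[C@H](/C=C(\COC(=O)CC(C)C)Br)[C@@H]1C[C@@H](/C(=C\CCBr)C)OC(C)=O | intermediate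
19 | homoallylic zinc bromide of 18, C3–ZnBr in place of C3–Br (formed in the flask) | C=C1C(=O)O[C@H](/C=C(\COC(=O)CC(C)C)Br)[C@@H]1C[C@@H](/C(=C\CC[Zn]Br)C)OC(C)=O | intermediate
20 | CNP0398030.1, (1(10)Z,4Z,6R,7R,9S)-9-acetoxy-15-(3-methylbutanoyloxy)germacra-1(10),4,11(13)-trien-12,6-olide | C=C1C(=O)O[C@@H]2/C=C(\COC(=O)CC(C)C)CC/C=C(/C)[C@@H](OC(C)=O)C[C@H]12 | target

Total step count: 12. Longest linear sequence: 10 steps (steps 1–6, 8, 10, 11, 12).

The step most likely to fail is step 12. The ten-membered ring may close too slowly, so that intermolecular coupling, protonation or β-hydride loss of the organozinc, or ionization of the allylic acetate by zerovalent palladium takes over. The fallback sets out from 18 and changes the nucleophile to boron. Dehydrobromination (DBU, toluene, 60 °C) should give the terminal diene F1. 9-BBN-H in THF should then add to its terminal CH2 to give the B-alkyl borane F2 (not isolated). A B-alkyl Suzuki–Miyaura macrocyclization (Pd(dppf)Cl2, AsPh3, Cs2CO3, DMF/THF/H2O, rt, high dilution) closes the same C3–C4 bond and comes back to the route at 20.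

Second is step 10. The lactol may lose water to 3-bromofuran under the acidic indium salts, the auxiliary may control the face of C7 poorly, and the ene-diol may cyclodehydrate during acid lactonization. The fallback sets out from 13 and changes the allyl metal to boron. Palladium-catalysed borylation of the allylic bromide (B2pin2, Pd2(dba)3, toluene/DMSO, 50 °C) should give the pinacol allylboronate F3. Its thermal allylboration of 15 (toluene, 60 °C) is neutral, syn-specific through a closed transition state, and has the auxiliary, of the handedness required for 16, bound as in the known 2-alkoxycarbonyl allylboronates. It comes back to the route at 16, which is lactonized to 17 as before.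

Third is step 6. The one-pot bromodesilylation may ionize the allylic acetate or add traces of HBr to the alkenes. The fallback sets out from 7 and works in two steps. HF·pyridine (THF, 0 °C) should give the primary alcohol F4, and Appel bromination (CBr4, PPh3, CH2Cl2, 0 °C) brings it back to the route at 8.

Further compounds
F1 | step 12 | (2E)-3-[(2S,3R)-3-[(2S,3Z)-2-(acetyloxy)-3-methylhexa-3,5-dien-1-yl]-4-methylidene-5-oxooxolan-2-yl]-2-bromoprop-2-en-1-yl 3-methylbutanoate | C=C1C(=O)O[C@H](/C=C(\COC(=O)CC(C)C)Br)[C@@H]1C[C@@H](/C(=C\C=C)C)OC(C)=O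
F2 | step 12 | B-alkyl-9-borabicyclo[3.3.1]nonane from F1, boron on C3 | C=C1C(=O)O[C@H](/C=C(\COC(=O)CC(C)C)Br)[C@@H]1C[C@@H](/C(=C\CCB1C2CCCC1CCC2)C)OC(C)=O
F3 | step 10 | 5-methyl-2-(2-phenylpropan-2-yl)cyclohexyl (2E,5S,6Z)-5-(acetyloxy)-9-bromo-6-methyl-2-[(4,4,5,5-tetramethyl-1,3,2-dioxaborolan-2-yl)methyl]nona-2,6-dienoate | CC1CCC(C(C1)OC(=O)/C(CB2OC(C)(C)C(C)(C)O2)=C/C[C@H](OC(C)=O)/C(C)=C\CCBr)C(C)(C)c1ccccc1
F4 | step 6 | (4S,5Z)-8-hydroxy-5-methylocta-1,5-dien-4-yl acetate | C=CC[C@H](OC(C)=O)/C(C)=C\CCO
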